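**Assumptions:** the target is taken exactly as drawn, (2S,2''R), which is kurarinol. Compounds 1, 6 and 10 are treated as catalogue chemicals. Compound 1 is sold as the cis/trans epoxide mixture made from orange-oil (R)-limonene.

## Retrosynthetic overview
1. Ring C is closed last. The O1–C2 bond forms by reversible oxa-Michael closure of the free chalcone, and crystallisation selects the 2S epimer against the fixed side-chain centre.
2. The chalcone Cα=Cβ bond comes from a Claisen–Schmidt condensation of a 3-alkylated, MOM-protected acetophenone with 2,4-bis(MOM)benzaldehyde.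
3. The key bond C8–CH2 (aryl–sp3) comes from a visible-light, Ni-catalysed decarboxylative coupling of a 3-iodoacetophenone with a redox-active ester.
4. The side-chain acid comes from (R)-limonene oxide: cleave C1–C2, oxidise CHO to CO2H, and add MeMgBr to the methyl ketone. Limonene C4 becomes C2''(R), and the carboxyl carbon leaves as CO2.
5. Ring order: rings A and B are bought as aromatics, the limonene ring is opened, and ring C is the only ring built (final step).

## Route

**Step 1**
Reactants: 1, (+)-(4R)-limonene 1,2-oxide (cis/trans mixture)
Product: 2, (3R)-6-oxo-3-(prop-1-en-2-yl)heptanal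
Conditions: H5IO6 (1.2 equiv), THF/H2O, 0 °C→rt
Reagents that add atoms: water, O (supplies one carbonyl oxygen; the other is the epoxide oxygen)
Why: Epoxide hydrolysis and Malaprade glycol cleavage run in one pot, both epoxide diastereomers converge on the same keto aldehyde, periodate ignores the isopropenyl group, and the untouched limonene C4 centre becomes C3 (R).

**Step 2**
Reactants: 2
Product: 3, (3R)-6-oxo-3-(prop-1-en-2-yl)heptanoic acid
Conditions: NaClO2, NaH2PO4, 2-methyl-2-butene (15 equiv), t-BuOH/H2O, 0 °C→rt
Reagents that add atoms: sodium chlorite, [Na+].[O-]Cl=O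
Why: Pinnick oxidation takes only the aldehyde, the scavenger keeps HOCl off the 1,1-disubstituted alkene, and the stereocentre is β to the carbonyl and so not enolisable.

**Step 3**
Reactants: 3
Product: 4, (3R)-6-hydroxy-6-methyl-3-(prop-1-en-2-yl)heptanoic acid
Conditions: MeMgBr (2.6 equiv), THF, −40→0 °C; aq. citric acid work-up
Reagents that add atoms: methylmagnesium bromide, C[Mg]Br
Why: In this Grignard addition the first equivalent forms the magnesium carboxylate, which is inert at or below 0 °C, so only the methyl ketone is attacked and the new carbinol carbon is not stereogenic.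

**Step 4**
Reactants: 4
Product: 5, 1,3-dioxoisoindolin-2-yl (3R)-6-hydroxy-6-methyl-3-(prop-1-en-2-yl)heptanoate (redox-active ester)
Conditions: N-hydroxyphthalimide (1.1 equiv), DIC (1.1 equiv), DMAP (5 mol %), CH2Cl2, rt
Reagents that add atoms: N-hydroxyphthalimide, O=C1c2ccccc2C(=O)N1O
Why: In this carbodiimide (Steglich-type) esterification the tertiary alcohol is too hindered to compete, either intermolecularly or by seven-membered lactonisation.

**Step 5**
Reactants: 6, 1-(2,4-dihydroxy-6-methoxyphenyl)ethan-1-one
Product: 7, 1-(2,4-dihydroxy-3-iodo-6-methoxyphenyl)ethan-1-one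
Conditions: I2 (0.4 equiv), HIO3 (0.2 equiv), EtOH/H2O, rt
Reagents that add atoms: iodine, II; iodic acid, OI(=O)=O
Why: This is an electrophilic aromatic iodination in which chelation of 2-OH to the acetyl group makes C3, between the two hydroxyls, the most nucleophilic carbon, the same selectivity seen with resacetophenone and in 2-iodoresorcinol formation.

**Step 6**
Reactants: 7
Product: 8, 1-[3-iodo-6-methoxy-2,4-bis(methoxymethoxy)phenyl]ethan-1-one
Conditions: NaH (2.5 equiv), MOMCl (2.6 equiv), DMF, 0 °C→rt
Reagents that add atoms: chloromethyl methyl ether, COCCl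
Why: Williamson-type O-alkylation of both phenoxides removes every acidic proton next to the C–I bond before the nickel step.

**Step 7 (key step)**
Reactants: 5 (1.0 equiv) and 8 (1.5 equiv; the excess is recovered)
Product: 9, 1-{3-[(2R)-5-hydroxy-5-methyl-2-(prop-1-en-2-yl)hexyl]-6-methoxy-2,4-bis(methoxymethoxy)phenyl}ethan-1-one
Conditions: NiBr2·dme (15 mol %), dtbbpy (18 mol %), Hantzsch ester (1.5 equiv), NaHCO3 (2 equiv), DMA (0.1 M), 427 nm LEDs, 25 °C, N2, 16 h
Reagents that add atoms: none
Why: Proposed new method: excitation of the Hantzsch ester/N-acyloxyphthalimide donor–acceptor pair reduces 5, N–O cleavage and CO2 loss give the primary homoallylic radical with its neighbouring stereocentre untouched, the same reductant turns over nickel, the weak C–I bond of 8 adds to low-valent Ni despite the two flanking OMOM groups (whose acetal oxygens can act as hemilabile donors), radical capture gives Ni(III) and ortho crowding speeds C(sp2)–C(sp3) reductive elimination, while 3-exo closure/1,2-vinyl shift of the radical (roughly 10^3–10^4 s^-1) should lose to capture at this Ni loading; the closest known reaction type is Ni-catalysed decarboxylative arylation of redox-active esters with unhindered aryl halides under photoredox/EDA conditions, which has not been shown for 2,6-dioxygenated aryl iodides or for β-stereogenic homoallylic radicals carrying a free tertiary alcohol.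

**Step 8**
Reactants: 10, 2,4-dihydroxybenzaldehyde
Product: 11, 2,4-bis(methoxymethoxy)benzaldehyde
Conditions: MOMCl (2.6 equiv), K2CO3, acetone, 0 °C→reflux
Reagents that add atoms: chloromethyl methyl ether, COCCl
Why: Routine phenol O-alkylation removes the phenoxide deactivation that otherwise stops the aldehyde from condensing.

**Step 9**
Reactants: 9 and 11 (1.2 equiv)
Product: 12, (E)-3-[2,4-bis(methoxymethoxy)phenyl]-1-{3-[(2R)-5-hydroxy-5-methyl-2-(prop-1-en-2-yl)hexyl]-6-methoxy-2,4-bis(methoxymethoxy)phenyl}prop-2-en-1-one
Conditions: KOH (50 % aq.), EtOH, rt, 36 h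
Reagents that add atoms: none
Why: Claisen–Schmidt condensation of two fully etherified partners gives the E-enone under thermodynamic control, and the tertiary alcohol, alkene and side-chain centre are inert to base.

**Step 10**
Reactants: 12
Product: 13, (E)-1-{2,4-dihydroxy-3-[(2R)-5-hydroxy-5-methyl-2-(prop-1-en-2-yl)hexyl]-6-methoxyphenyl}-3-(2,4-dihydroxyphenyl)prop-2-en-1-one (kuraridinol)
Conditions: TMSOTf (10 equiv), 2,2'-bipyridyl (15 equiv), MeCN, 0 °C→rt, dark; then H2O, KF, rt
Reagents that add atoms: none
Why: Non-acidic aryl-MOM cleavage converts each ArOMOM into ArOTMS, which is hydrolysed on work-up together with any tertiary O-TMS, so the isopropenyl group, the tertiary alcohol and the 2-hydroxychalcone/flavylium manifold never meet Brønsted acid.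

**Step 11**
Reactants: 13 (used crude; any flavanone already present is carried along)
Product: 14, (2S)-2-(2,4-dihydroxyphenyl)-7-hydroxy-8-[(2R)-5-hydroxy-5-methyl-2-(prop-1-en-2-yl)hexyl]-5-methoxy-2,3-dihydro-4H-chromen-4-one (target)
Conditions: NaOAc, EtOH, reflux, N2; then Et3N (0.3 equiv), i-PrOH/H2O 1:4, seeds of 14, 45↔20 °C cycling, 72 h; filter, wash with pH 5 water
Reagents that add atoms: none
Why: Proposed new method: the only free ortho-hydroxyl (2'-OH, since 6' is OMe) closes ring C by 6-endo oxa-Michael addition, mild base keeps this addition reversible so 13 and both C2 epimers interconvert (the 2',4'-dihydroxyphenyl group accelerates the retro-addition by quinone-methide-type push), and because the limonene-derived (R) centre makes the epimers diastereomers, seeded crystallisation of the (2S,2''R) form drains the roughly 1:1 solution equilibrium into one isomer; the closest known reaction types are base-mediated chalcone–flavanone isomerisation and crystallisation-induced diastereomer transformation of epimerisable centres, not yet shown for a flavanone C2 governed by a remote side-chain centre.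

## Compound list
1 | (+)-(4R)-limonene 1,2-oxide (cis/trans) | CC12OC1C[C@@H](CC2)C(C)=C | starting material
2 | (3R)-6-oxo-3-(prop-1-en-2-yl)heptanal | CC(=O)CC[C@H](CC=O)C(C)=C | intermediate
3 | (3R)-6-oxo-3-(prop-1-en-2-yl)heptanoic acid | CC(=O)CC[C@H](CC(=O)O)C(C)=C | intermediate
4 | (3R)-6-hydroxy-6-methyl-3-(prop-1-en-2-yl)heptanoic acid | CC(C)(O)CC[C@H](CC(=O)O)C(C)=C | intermediate
5 | N-(acyloxy)phthalimide of 4 | CC(C)(O)CC[C@H](CC(=O)ON1C(=O)c2ccccc2C1=O)C(C)=C | intermediate
6 | 1-(2,4-dihydroxy-6-methoxyphenyl)ethan-1-one | CC(=O)c1c(O)cc(O)cc1OC | starting material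
7 | 1-(2,4-dihydroxy-3-iodo-6-methoxyphenyl)ethan-1-one | CC(=O)c1c(O)c(I)c(O)cc1OC | intermediate
8 | 1-[3-iodo-6-methoxy-2,4-bis(methoxymethoxy)phenyl]ethan-1-one | CC(=O)c1c(OCOC)c(I)c(OCOC)cc1OC | intermediate
9 | 3-[(2R)-hydroxylavandulyl]-6-methoxy-2,4-bis(MOM)acetophenone | CC(=O)c1c(OCOC)c(C[C@@H](CCC(C)(C)O)C(C)=C)c(OCOC)cc1OC | intermediate
10 | 2,4-dihydroxybenzaldehyde | O=Cc1ccc(O)cc1O | starting material
11 | 2,4-bis(methoxymethoxy)benzaldehyde | O=Cc1ccc(OCOC)cc1OCOC | intermediate
12 | tetra-MOM (E)-chalcone | COCOc1ccc(/C=C/C(=O)c2c(OC)cc(OCOC)c(C[C@@H](CCC(C)(C)O)C(C)=C)c2OCOC)c(OCOC)c1 | intermediate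
13 | kuraridinol, free (E)-chalcone | COc1cc(O)c(C[C@@H](CCC(C)(C)O)C(C)=C)c(O)c1C(=O)/C=C/c1ccc(O)cc1O | intermediate
14 | (2S,2''R)-kurarinol | C=C(C)[C@H](CCC(C)(C)O)Cc1c(O)cc(OC)c2c1O[C@H](c1ccc(O)cc1O)CC2=O | target

## Step count
- Total steps: 11
- Longest linear sequence: 8 (Steps 1, 2, 3, 4, 7, 9, 10, 11)

## Three steps most likely to fail

**1. Step 7 (proposed new coupling).**
- Risk: slow oxidative addition or radical capture at the di-ortho-substituted aryl–Ni centre. This would give protodeiodinated arene, the decarboxylated alkane, or the vinyl-shifted isomer.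
- Fallback (known chemistry, two more steps): split the bond formation into two established reactions.
  - Photochemical decarboxylative borylation of 5 (B2cat2, DMAc, blue LEDs, then pinacol/Et3N), followed by KHF2 to give the primary alkyl trifluoroborate.
  - Pd(OAc)2/RuPhos B-alkyl Suzuki–Miyaura coupling with 8, a catalyst system that accepts di-ortho-substituted aryl halides.

**2. Step 11 (proposed new crystallisation-driven control of C2).**
- Risk: the 2R epimer, a mixed solid, or an oil separates instead of the 2S epimer. The first seeds also have to come from a small HPLC-separated batch, assigned by CD.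
- Fallback (known chemistry): run only the NaOAc ring closure and separate the two C2 epimers by preparative chromatography, which works on achiral phases because they are diastereomers. Re-equilibrate the unwanted 2R epimer with base and recycle it.

**3. Step 10 (fourfold MOM removal on the free-chalcone manifold).**
- Risk: incomplete cleavage, or side reactions of the enone or the 2-hydroxychalcone.
- Fallback: change the endgame order.
  - Unmask only the carbonyl-flanked 2'-OMOM by chelation-assisted cleavage (MgBr2·OEt2).
  - Close ring C on the tri-MOM chalcone with NaOAc.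
  - Remove the remaining three MOM groups from the flavanone, where no enone or flavylium pathway exists.
  - Finish with the Step 11 equilibration.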